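## The problem

Target 23 is a linear array of three heteroaromatic rings. A 6-bromo-4-methoxyindole is bonded through C3 to C5 of an oxazole, and oxazole C2 carries a 5-bromo-1H-pyrrol-2-yl group (pyrrole B). There is no stereocentre, so nothing can relay stereochemical information; the problems are regiochemical, plus one alkene geometry that the chosen route creates and must hold.

The benzene ring is the hard part. Oxygen at C4 and bromine at C6 are meta to each other. Bromine cannot be placed at C6 of a 4-methoxyindole by substitution, because the methoxy group directs to C5 and C7 and the pyrrole ring is more reactive still. The C4 methoxy group also sits peri to the C3 oxazolyl group. The oxazole must be 2,5-disubstituted with C4–H free.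

The fragile elements are the 2-bromopyrrole with free N–H (sensitive to acid, oxidants and light) and the two C–Br bonds, which exclude organolithium reagents, dissolving metals and hydrogenation once they are present.

The enabling feature is that indole carbons C4, C5, C6 and C7 form a four-carbon chain bridging C3a and C7a, which are C3 and C2 of a pyrrole (pyrrole A). Written as O=C=CH–C(Br)=CH– on pyrrole C2, this chain is a dienylketene whose terminal carbon can bond to pyrrole C3. Oxygen then arrives at C4 and bromine at C6 by connectivity alone, and an oxazolyl group at C4 of pyrrole A becomes the indole C3 substituent.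

## Retrosynthesis

**23 back to 21.** The two N–S bonds and the O–CH3 bond are cut. Both nitrogens of 23 are unmasked last from the N,N'-ditosyl ether 22, which comes from phenol 21 by O-methylation. Methylating while both nitrogens are sulfonylated leaves oxygen as the only nucleophile; the reverse order would expose two acidic N–H groups to the alkylating agent. The forward steps only need hydroxide to attack sulfur without touching the aryl bromides.

**21 back to 18 (the strategic cut).** The C3a–C4 bond is cut, opening the benzene ring to dienylketene 19, which is traced to diazoketone 18 by a Wolff rearrangement; dienone 20 lies between 19 and 21. The neighbouring choice, building the pyrrole ring of the indole onto a finished benzene, would need a 1,2,3,5-tetrasubstituted arene with bromine and oxygen already meta. Here that pattern is written into an open chain, and the precursor contains only rings that are bought or made by condensation. The forward reaction must generate the ketene without a nucleophile present, close at carbon rather than nitrogen, and start from the alkene isomer with the ketene cis to pyrrole A.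

**18 back to 15.** The bond between the carbonyl carbon and the diazo carbon is cut, giving acid 16 (activated as chloride 17) and a diazomethane equivalent; 16 comes from methyl ester 15. One carbon is added by a standard acylation rather than by carrying a four-carbon bromo building block. The ester cleavage must not remove the tosyl groups or scramble the alkene.

**15 back to 11 and 14.** The C=C bond is cut by a Horner–Wadsworth–Emmons disconnection to aldehyde 11 and bromophosphonate 14, which is made from the purchasable phosphonate 12 through dibromide 13. The olefination is placed after the oxazole and both tosyl groups are in position. The kinetically formed alkene isomer then meets only two further steps before the key step, and none of them involves a phosphine, iodide or strong base. The forward step must deliver the isomer with pyrrole A cis to the ester.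

**11 back to 10.** Both N–S bonds are cut at once. Leaving ring A unprotected until this point saves a step and keeps its aldehyde a poorly electrophilic vinylogous formamide during the amine chemistry. The forward step must sulfonylate a hindered 2,5-disubstituted pyrrole nitrogen as well as the unhindered one.

**10 back to 6 and 7.** The oxazole O1–C5 bond is cut to keto amide 9 (Robinson–Gabriel), and the amide C–N bond is cut to ammonium salt 6 and 5-bromo-1H-pyrrole-2-carboxylic acid 7, via active ester 8. This places the oxazole with the required 2,5-pattern, whereas condensing a haloketone with a primary amide would give the 2,4-isomer. The bromine of pyrrole B is bought in 7, so no late halogenation is needed.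

**6 back to 1 and 2.** The C–N bond is cut to azide 4 (reduced through aminophosphonium salt 5) and then to chloroketone 3. The bond from C4 of pyrrole A to the ketone carbon is cut by a Friedel–Crafts disconnection to 1H-pyrrole-2-carbaldehyde 1 and chloroacetyl chloride 2. The formyl group of 1 both directs the acylation to C4 and later becomes the anchor of the dienylketene chain.

## Roads not taken

**Alternative 1:** Paal–Knorr closure of pyrrole B. The two N–C bonds of pyrrole B are cut, and ketoaldehyde A2 would be condensed with NH4OAc to give the N-tosyl indole A1, which lacks the pyrrole bromine.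
- Merits: the ring closure is among the most reliable heterocycle syntheses, and the sensitive bromopyrrole is not carried through the route. In the certainty of its key step this road is better than the chosen plan.
- Weak points: A1 still needs bromination at pyrrole C5 in the presence of free pyrrole C3 and C4, oxazole C4–H and a methoxy-activated benzene ring. A2 combines a 2-acyloxazole with a free aldehyde and is prone to furan formation and aldol reactions. Above all, A2 already contains the 6-bromo-4-methoxyindole, so the hardest part of the target is left unsolved.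
- Comparison: the chosen plan uses a less certain key step but solves the benzene pattern by connectivity and brings the pyrrole bromine in with acid 7.

**Alternative 2:** Cadogan–Sundberg closure. N1–C2 is cut, and P(OEt)3 would deoxygenate the nitro group of the 1,1-diarylethene A4 so that nitrogen bonds to the terminal vinyl carbon, giving A3 with the indole N–H already free.
- Merits: the reaction class is established for α-aryl-2-nitrostyrenes, the assembly is convergent, and the count after the key step is one step shorter.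
- Weak points: A4 carries a 2,6-disubstituted aryl group on a 1,1-disubstituted alkene. Forming that hindered bond by cross-coupling while two other C–Br bonds must survive is the real difficulty. The nitroarene is again a 1,2,3,5-tetrasubstituted benzene. Hot P(OEt)3 brings N-ethylation and N–O by-products, and the nitrogen could instead close a six-membered ring onto oxazole C4.
- Comparison: this road has the better-known key reaction; the chosen plan needs no pre-functionalised arene and no metal-catalysed coupling next to aryl bromides.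

**Alternative 3:** Aryne annulation. N1–C7a and C3–C3a are cut. CsF would release the aryne from silyl triflate A6; the sulfonamide anion of ketone A7 would add at the carbon distal to the methoxy group, and the resulting aryl anion would add to the ketone, giving A5 after dehydration. A5 is identical with compound 22 of the chosen route.
- Merits: this is the most convergent road. Two bonds form in one operation, the methoxy group steers the addition in the right sense, and the product is one step from 23. If A6 and A7 were at hand it would be shorter than the chosen plan.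
- Weak points: A6 is a tetrasubstituted benzene with ortho silyl and triflate groups plus a bromine, and the usual metalation routes to such precursors clash with the C–Br bond. A7 needs its own multistep synthesis. Its enolate can compete with the sulfonamide nitrogen for the aryne, and the aryl anion can be protonated before it reaches the heteroaryl ketone.
- Comparison: the chosen plan sets against this its purchasable starting materials, the absence of organometallic steps once bromine is present, and oxygen and bromine positions fixed by the chain rather than by aryne polarisation.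

Key step: step 11

Remark on the chemistry: acid 7 and phosphonate 12 are taken to be purchasable, and bromophosphonate 14 is made in step 7. The target has no stereocentre; the only stereochemical element of the route is the E geometry of the bromoalkene in 15 to 19 (pyrrole A cis to the carbonyl group).

## Route

Step 1
Reactants: 1 1H-pyrrole-2-carbaldehyde; 2 chloroacetyl chloride
Product: 3 4-(2-chloroacetyl)-1H-pyrrole-2-carbaldehyde
Conditions: AlCl3, CH2Cl2, 0 °C to rt
Reagents that add atoms: none
Why: Friedel–Crafts acylation; the AlCl3-complexed formyl group deactivates the conjugated positions C3 and C5, so the acylium ion should attack C4.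

Step 2
Reactants: 3 4-(2-chloroacetyl)-1H-pyrrole-2-carbaldehyde
Product: 4 4-(2-azidoacetyl)-1H-pyrrole-2-carbaldehyde
Conditions: NaN3, acetone/H2O, rt
Reagents that add atoms: sodium azide, [Na+].[N-]=[N+]=[N-]
Why: SN2 displacement at an α-halo ketone, which is fast at room temperature without base; the low-molecular-weight azide is kept in solution and used directly.

Step 3
Reactants: 4 4-(2-azidoacetyl)-1H-pyrrole-2-carbaldehyde
Product: 6 2-(5-formyl-1H-pyrrol-3-yl)-2-oxoethan-1-aminium 4-methylbenzenesulfonate, via aminophosphonium tosylate 5 (not isolated)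
Conditions: PPh3, TsOH·H2O, THF/H2O, rt
Reagents that add atoms: 4-methylbenzenesulfonic acid (counter-ion), Cc1ccc(cc1)S(=O)(=O)O
Why: Staudinger reduction run in the presence of acid; the iminophosphorane is protonated as it forms (5), so it cannot undergo aza-Wittig reaction with the formyl or keto group, and hydrolysis gives the ammonium salt without ever freeing the amine.

Step 4
Reactants: 6 2-(5-formyl-1H-pyrrol-3-yl)-2-oxoethan-1-aminium 4-methylbenzenesulfonate; 7 5-bromo-1H-pyrrole-2-carboxylic acid
Product: 9 5-bromo-N-[2-(5-formyl-1H-pyrrol-3-yl)-2-oxoethyl]-1H-pyrrole-2-carboxamide, via benzotriazolyl active ester 8 (not isolated)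
Conditions: 7, EDC·HCl, HOBt, DMF, 0 °C; then 6, i-Pr2NEt (slow addition), 0 °C to rt
Reagents that add atoms: none
Why: Carbodiimide/HOBt amide coupling; the amine is released only in the presence of preformed 8, so irreversible N-acylation should outrun reversible imine formation with the weakly electrophilic N–H pyrrole aldehyde and self-condensation of the aminoketone.

Step 5
Reactants: 9 5-bromo-N-[2-(5-formyl-1H-pyrrol-3-yl)-2-oxoethyl]-1H-pyrrole-2-carboxamide
Product: 10 4-[2-(5-bromo-1H-pyrrol-2-yl)-1,3-oxazol-5-yl]-1H-pyrrole-2-carbaldehyde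
Conditions: PPh3, I2, Et3N, CH2Cl2, 0 °C to rt (PPh3 and I2 premixed)
Reagents that add atoms: none
Why: Robinson–Gabriel cyclodehydration of a 2-acylamino ketone; the amide oxygen closes onto the activated ketone carbon and water leaves as Ph3PO, giving the 2,5-disubstituted oxazole with C4–H. The mild basic conditions spare the bromopyrrole and the aldehyde, and premixing keeps free iodine away from the pyrroles.

Step 6
Reactants: 10 4-[2-(5-bromo-1H-pyrrol-2-yl)-1,3-oxazol-5-yl]-1H-pyrrole-2-carbaldehyde
Product: 11 4-[2-(5-bromo-1-tosyl-1H-pyrrol-2-yl)-1,3-oxazol-5-yl]-1-tosyl-1H-pyrrole-2-carbaldehyde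
Conditions: NaH, TsCl, THF/DMF, 0 °C to rt
Reagents that add atoms: 4-methylbenzenesulfonyl chloride, Cc1ccc(cc1)S(Cl)(=O)=O
Why: N-sulfonylation of both pyrrolide anions in one operation. On ring A the tosyl group later keeps nitrogen from capturing the ketene and makes the aldehyde a normal electrophile; on ring B it stabilises the 2-bromopyrrole and blocks N-methylation in step 12.

Step 7
Reactants: 12 methyl 2-[bis(2,2,2-trifluoroethoxy)phosphoryl]acetate
Product: 14 methyl 2-bromo-2-[bis(2,2,2-trifluoroethoxy)phosphoryl]acetate, via dibromophosphonate 13 (not isolated)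
Conditions: Br2, NaOH (aq), 0 °C; then SnCl2, EtOH/H2O, 0 °C
Reagents that add atoms: bromine, BrBr
Why: Exhaustive hypobromite bromination of the doubly activated methylene followed by reductive removal of one bromine with SnCl2; this avoids the mixtures of unbrominated, mono- and dibrominated phosphonate that direct monobromination tends to give.

Step 8
Reactants: 11 4-[2-(5-bromo-1-tosyl-1H-pyrrol-2-yl)-1,3-oxazol-5-yl]-1-tosyl-1H-pyrrole-2-carbaldehyde; 14 methyl 2-bromo-2-[bis(2,2,2-trifluoroethoxy)phosphoryl]acetate
Product: 15 methyl (E)-2-bromo-3-{4-[2-(5-bromo-1-tosyl-1H-pyrrol-2-yl)-1,3-oxazol-5-yl]-1-tosyl-1H-pyrrol-2-yl}prop-2-enoate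
Conditions: 14, t-BuOK, 18-crown-6, THF, −78 °C; then 11
Reagents that add atoms: none
Why: Horner–Wadsworth–Emmons olefination under Still–Gennari-type kinetic control; the electron-poor trifluoroethyl phosphonate with a dissociated potassium counter-ion should place the aryl group cis to the ester, which with bromine on the α-carbon is the E isomer. The phosphonate anion is preformed, so no free alkoxide meets the N-tosyl groups.

Step 9
Reactants: 15 methyl (E)-2-bromo-3-{4-[2-(5-bromo-1-tosyl-1H-pyrrol-2-yl)-1,3-oxazol-5-yl]-1-tosyl-1H-pyrrol-2-yl}prop-2-enoate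
Product: 16 (E)-2-bromo-3-{4-[2-(5-bromo-1-tosyl-1H-pyrrol-2-yl)-1,3-oxazol-5-yl]-1-tosyl-1H-pyrrol-2-yl}prop-2-enoic acid
Conditions: Me3SnOH, 1,2-dichloroethane, 70 °C; then 1 M HCl
Reagents that add atoms: trimethyltin hydroxide, C[Sn](C)(C)O
Why: Methyl ester cleavage with Me3SnOH, a near-neutral method that should leave the N-tosyl groups in place and avoid the conjugate addition of hydroxide that could scramble the alkene geometry.

Step 10
Reactants: 16 (E)-2-bromo-3-{4-[2-(5-bromo-1-tosyl-1H-pyrrol-2-yl)-1,3-oxazol-5-yl]-1-tosyl-1H-pyrrol-2-yl}prop-2-enoic acid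
Product: 18 (E)-3-bromo-1-diazo-4-{4-[2-(5-bromo-1-tosyl-1H-pyrrol-2-yl)-1,3-oxazol-5-yl]-1-tosyl-1H-pyrrol-2-yl}but-3-en-2-one, via acid chloride 17 (not isolated)
Conditions: (COCl)2, DMF (cat.), CH2Cl2, 0 °C to rt; then TMSCHN2, THF/MeCN, 0 °C
Reagents that add atoms: oxalyl chloride (chlorine of 17 only), ClC(=O)C(Cl)=O; trimethylsilyldiazomethane, C[Si](C)(C)C=[N+]=[N-]
Why: Acylation of a diazoalkane by an acid chloride, as in the first stage of an Arndt–Eistert sequence; the trisubstituted bromoalkene is a poor dipolarophile and the bulky silyl diazoalkane at 0 °C should further disfavour pyrazoline formation.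

Step 11
Reactants: 18 (E)-3-bromo-1-diazo-4-{4-[2-(5-bromo-1-tosyl-1H-pyrrol-2-yl)-1,3-oxazol-5-yl]-1-tosyl-1H-pyrrol-2-yl}but-3-en-2-one
Product: 21 6-bromo-3-[2-(5-bromo-1-tosyl-1H-pyrrol-2-yl)-1,3-oxazol-5-yl]-1-tosyl-1H-indol-4-ol, via dienylketene 19 (not isolated), via 3aH-indol-4-one 20 (not isolated)
Conditions: hν (450 nm LEDs), degassed PhMe (0.01 M), rt; then 80 °C
Reagents that add atoms: none
Why: Proposed new method: visible-light Wolff rearrangement of 18 expels N2 with 1,2-shift of the bromovinyl group and gives dienylketene 19, in which the ketene, the bromoalkene and the C2–C3 bond of pyrrole A form a hexatriene held in the reactive cis arrangement by the E geometry. On warming, a thermal disrotatory six-electron electrocyclisation bonds the ketene carbon to pyrrole C3 (the C3a–C4 bond) and closes the six-membered carbocycle as dienone 20. Enolisation of 20, a proton shift from C3a to oxygen, restores the aromatic pyrrole, makes the sequence irreversible and gives phenol 21. The closest known reaction types are the dienylketene electrocyclisation that ends the Danheiser benzannulation, including its diazoketone variant with heteroaryl ketenes, and the Ac2O closure of pyrrolyl Stobbe half-esters to 4-acetoxyindoles; a bromine-bearing dienylketene generated directly from an enoyl diazomethane on a pyrrole has no direct precedent. No stereocentre is created, since C3a of 20 is sp3 only transiently. The step needs closure at carbon and not at nitrogen, which the N-tosyl group of ring A secures, and it needs the ketene cis to the pyrrole, which the alkene geometry set in step 8 secures. Oxygen at C4 and bromine at C6 follow from their positions in the chain, and C3 is the only free ring carbon next to the chain, so no regioisomeric closure is available.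

Step 12
Reactants: 21 6-bromo-3-[2-(5-bromo-1-tosyl-1H-pyrrol-2-yl)-1,3-oxazol-5-yl]-1-tosyl-1H-indol-4-ol
Product: 22 6-bromo-3-[2-(5-bromo-1-tosyl-1H-pyrrol-2-yl)-1,3-oxazol-5-yl]-4-methoxy-1-tosyl-1H-indole
Conditions: MeI, K2CO3, acetone, rt
Reagents that add atoms: iodomethane, CI
Why: Williamson O-methylation of the phenoxide; both ring nitrogens carry tosyl groups, so oxygen is the only site that can be alkylated.

Step 13
Reactants: 22 6-bromo-3-[2-(5-bromo-1-tosyl-1H-pyrrol-2-yl)-1,3-oxazol-5-yl]-4-methoxy-1-tosyl-1H-indole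
Product: 23 6-bromo-3-[2-(5-bromo-1H-pyrrol-2-yl)-1,3-oxazol-5-yl]-4-methoxy-1H-indole
Conditions: NaOH (aq), 1,4-dioxane, 80 °C; then NH4Cl (aq)
Reagents that add atoms: none
Why: Nucleophilic N-desulfonylation; hydroxide attacks sulfur and releases the indolide and pyrrolide anions. The alcohol-free medium avoids alkyl tosylates that could N-alkylate the product, and the aryl bromides, oxazole and methyl ether are inert to aqueous base.

## Compound list

1 | 1H-pyrrole-2-carbaldehyde | O=Cc1ccc[nH]1 | starting material
2 | chloroacetyl chloride | ClCC(Cl)=O | starting material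
3 | 4-(2-chloroacetyl)-1H-pyrrole-2-carbaldehyde | O=Cc1cc(C(=O)CCl)c[nH]1 | intermediate
4 | 4-(2-azidoacetyl)-1H-pyrrole-2-carbaldehyde | O=Cc1cc(C(=O)CN=[N+]=[N-])c[nH]1 | intermediate
5 | {[2-(5-formyl-1H-pyrrol-3-yl)-2-oxoethyl]amino}triphenylphosphonium 4-methylbenzenesulfonate (formed in the flask, not isolated) | O=Cc1cc(C(=O)CN[P+](c2ccccc2)(c2ccccc2)c2ccccc2)c[nH]1.Cc1ccc(cc1)S(=O)(=O)[O-] | intermediate
6 | 2-(5-formyl-1H-pyrrol-3-yl)-2-oxoethan-1-aminium 4-methylbenzenesulfonate | O=Cc1cc(C(=O)C[NH3+])c[nH]1.Cc1ccc(cc1)S(=O)(=O)[O-] | intermediate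
7 | 5-bromo-1H-pyrrole-2-carboxylic acid | OC(=O)c1ccc(Br)[nH]1 | starting material
8 | 1H-benzotriazol-1-yl 5-bromo-1H-pyrrole-2-carboxylate (formed in the flask, not isolated) | O=C(On1nnc2ccccc12)c1ccc(Br)[nH]1 | intermediate
9 | 5-bromo-N-[2-(5-formyl-1H-pyrrol-3-yl)-2-oxoethyl]-1H-pyrrole-2-carboxamide | O=Cc1cc(C(=O)CNC(=O)c2ccc(Br)[nH]2)c[nH]1 | intermediate
10 | 4-[2-(5-bromo-1H-pyrrol-2-yl)-1,3-oxazol-5-yl]-1H-pyrrole-2-carbaldehyde | O=Cc1cc(-c2cnc(-c3ccc(Br)[nH]3)o2)c[nH]1 | intermediate
11 | 4-[2-(5-bromo-1-tosyl-1H-pyrrol-2-yl)-1,3-oxazol-5-yl]-1-tosyl-1H-pyrrole-2-carbaldehyde | O=Cc1cc(-c2cnc(-c3ccc(Br)n3S(=O)(=O)c3ccc(C)cc3)o2)cn1S(=O)(=O)c1ccc(C)cc1 | intermediate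
12 | methyl 2-[bis(2,2,2-trifluoroethoxy)phosphoryl]acetate | COC(=O)CP(=O)(OCC(F)(F)F)OCC(F)(F)F | starting material
13 | methyl 2,2-dibromo-2-[bis(2,2,2-trifluoroethoxy)phosphoryl]acetate (formed in the flask, not isolated) | COC(=O)C(Br)(Br)P(=O)(OCC(F)(F)F)OCC(F)(F)F | intermediate
14 | methyl 2-bromo-2-[bis(2,2,2-trifluoroethoxy)phosphoryl]acetate (racemic) | COC(=O)C(Br)P(=O)(OCC(F)(F)F)OCC(F)(F)F | intermediate
15 | methyl (E)-2-bromo-3-{4-[2-(5-bromo-1-tosyl-1H-pyrrol-2-yl)-1,3-oxazol-5-yl]-1-tosyl-1H-pyrrol-2-yl}prop-2-enoate | COC(=O)/C(Br)=C\c1cc(-c2cnc(-c3ccc(Br)n3S(=O)(=O)c3ccc(C)cc3)o2)cn1S(=O)(=O)c1ccc(C)cc1 | intermediate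
16 | (E)-2-bromo-3-{4-[2-(5-bromo-1-tosyl-1H-pyrrol-2-yl)-1,3-oxazol-5-yl]-1-tosyl-1H-pyrrol-2-yl}prop-2-enoic acid | OC(=O)/C(Br)=C\c1cc(-c2cnc(-c3ccc(Br)n3S(=O)(=O)c3ccc(C)cc3)o2)cn1S(=O)(=O)c1ccc(C)cc1 | intermediate
17 | (E)-2-bromo-3-{4-[2-(5-bromo-1-tosyl-1H-pyrrol-2-yl)-1,3-oxazol-5-yl]-1-tosyl-1H-pyrrol-2-yl}prop-2-enoyl chloride (formed in the flask, not isolated) | ClC(=O)/C(Br)=C\c1cc(-c2cnc(-c3ccc(Br)n3S(=O)(=O)c3ccc(C)cc3)o2)cn1S(=O)(=O)c1ccc(C)cc1 | intermediate
18 | (E)-3-bromo-1-diazo-4-{4-[2-(5-bromo-1-tosyl-1H-pyrrol-2-yl)-1,3-oxazol-5-yl]-1-tosyl-1H-pyrrol-2-yl}but-3-en-2-one | [N-]=[N+]=CC(=O)/C(Br)=C\c1cc(-c2cnc(-c3ccc(Br)n3S(=O)(=O)c3ccc(C)cc3)o2)cn1S(=O)(=O)c1ccc(C)cc1 | intermediate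
19 | (E)-3-bromo-4-{4-[2-(5-bromo-1-tosyl-1H-pyrrol-2-yl)-1,3-oxazol-5-yl]-1-tosyl-1H-pyrrol-2-yl}buta-1,3-dien-1-one (formed in the flask, not isolated) | O=C=C/C(Br)=C\c1cc(-c2cnc(-c3ccc(Br)n3S(=O)(=O)c3ccc(C)cc3)o2)cn1S(=O)(=O)c1ccc(C)cc1 | intermediate
20 | 6-bromo-3-[2-(5-bromo-1-tosyl-1H-pyrrol-2-yl)-1,3-oxazol-5-yl]-1-tosyl-1,3a-dihydro-4H-indol-4-one (racemic at C3a, formed in the flask, not isolated) | O=C1C=C(Br)C=C2N(S(=O)(=O)c3ccc(C)cc3)C=C(c3cnc(-c4ccc(Br)n4S(=O)(=O)c4ccc(C)cc4)o3)C12 | intermediate
21 | 6-bromo-3-[2-(5-bromo-1-tosyl-1H-pyrrol-2-yl)-1,3-oxazol-5-yl]-1-tosyl-1H-indol-4-ol | Oc1cc(Br)cc2n(S(=O)(=O)c3ccc(C)cc3)cc(-c3cnc(-c4ccc(Br)n4S(=O)(=O)c4ccc(C)cc4)o3)c12 | intermediate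
22 | 6-bromo-3-[2-(5-bromo-1-tosyl-1H-pyrrol-2-yl)-1,3-oxazol-5-yl]-4-methoxy-1-tosyl-1H-indole | COc1cc(Br)cc2n(S(=O)(=O)c3ccc(C)cc3)cc(-c3cnc(-c4ccc(Br)n4S(=O)(=O)c4ccc(C)cc4)o3)c12 | intermediate
23 | 6-bromo-3-[2-(5-bromo-1H-pyrrol-2-yl)-1,3-oxazol-5-yl]-4-methoxy-1H-indole | COc1cc(Br)cc2[nH]cc(-c3cnc(-c4ccc(Br)[nH]4)o3)c12 | target

## Step count and least certain steps

Total: 13 steps. Longest linear sequence: 12 steps (1 to 23 through steps 1 to 6 and 8 to 13); step 7 is a one-step side branch.

**Step 11 (key step).** The ketene 19, formed without an external trap, may be consumed by dimerisation or by reaction with unreacted diazoketone before the dearomatising closure onto the tosylpyrrole takes place. Irradiation may also isomerise the bromoalkene to the geometry that cannot reach C3.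
Fallback, from 18 back to 21 by known reactions: the ketene is trapped deliberately. Irradiation of 18 in THF/water (or AgO2CPh and Et3N in aqueous dioxane), the ordinary Arndt–Eistert homologation, should give (E)-3-bromo-4-{4-[2-(5-bromo-1-tosylpyrrol-2-yl)oxazol-5-yl]-1-tosylpyrrol-2-yl}but-3-enoic acid F1. Heating F1 with Ac2O and NaOAc, the classical closure of 4-(pyrrol-2-yl)but-3-enoic acids, should give the 4-acetoxyindole F2; under these conditions the alkene geometry can equilibrate through the dienolate of the mixed anhydride. Brief treatment of F2 with K2CO3 in MeOH at 0 °C removes the acetate and rejoins the route at 21.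

**Step 3.** While the aminophosphonium salt is hydrolysed, nitrogen may condense with the formyl group or with the ketone of a second molecule (dihydropyrazine formation), and protonation of PPh3 may slow the azide reduction.
Fallback, from 3 back to 9: a Delépine amination, in which nitrogen is never unprotonated. Chloroketone 3 with hexamethylenetetramine and catalytic NaI in CHCl3 gives the hexaminium chloride F3. Ethanolic HCl cleaves F3 to 2-(5-formyl-1H-pyrrol-3-yl)-2-oxoethan-1-aminium chloride F4, which is freed from NH4Cl by filtration and coupled with 7 under the conditions of step 4 to give 9.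

**Step 8.** Geometric selectivity may erode with this hindered N-sulfonyl heteroaryl aldehyde, giving material in which pyrrole A is trans to the ester and which cannot cyclise later.
Fallback, from 11 back to 15: the isomer mixture is converged through an alkyne. The crude mixture of 15 and its Z isomer, methyl (Z)-2-bromo-3-{...}prop-2-enoate F5, is dehydrobrominated with DBU to the methyl 3-(pyrrol-2-yl)propiolate F6. Pd(PPh3)4-catalysed syn-hydrostannation of F6 with Bu3SnH places tin on the ester-bearing carbon and hydrogen cis to it, giving the α-stannyl acrylate F7 with pyrrole A cis to the ester. Bromodestannylation of F7 with NBS proceeds with retention and returns geometrically defined 15.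

**Step 10.** The diazoalkane may add as a 1,3-dipole across the enoyl chloride, and HCl may add reversibly to the acid chloride and scramble the alkene geometry.
Fallback, from 16 back to 18: detrifluoroacetylative diazo transfer, the established route to α,β-unsaturated diazoketones that avoids acid chlorides. Acid 16 is coupled with N,O-dimethylhydroxylamine to the Weinreb amide F8, and MeMgBr at low temperature gives the methyl ketone (E)-3-bromo-4-{...}but-3-en-2-one F9. Its kinetic enolate (LiHMDS, −78 °C) is acylated with 2,2,2-trifluoroethyl trifluoroacetate to the trifluoroacetyl diketone F10, and treatment of F10 with MsN3, Et3N and water in MeCN transfers the diazo group with loss of the trifluoroacetyl group to give 18.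

## Further compounds

F1 | step 11 | (E)-3-bromo-4-{4-[2-(5-bromo-1-tosyl-1H-pyrrol-2-yl)-1,3-oxazol-5-yl]-1-tosyl-1H-pyrrol-2-yl}but-3-enoic acid | OC(=O)C/C(Br)=C\c1cc(-c2cnc(-c3ccc(Br)n3S(=O)(=O)c3ccc(C)cc3)o2)cn1S(=O)(=O)c1ccc(C)cc1
F2 | step 11 | 6-bromo-3-[2-(5-bromo-1-tosyl-1H-pyrrol-2-yl)-1,3-oxazol-5-yl]-1-tosyl-1H-indol-4-yl acetate | CC(=O)Oc1cc(Br)cc2n(S(=O)(=O)c3ccc(C)cc3)cc(-c3cnc(-c4ccc(Br)n4S(=O)(=O)c4ccc(C)cc4)o3)c12
F3 | step 3 | 1-[2-(5-formyl-1H-pyrrol-3-yl)-2-oxoethyl]-1,3,5,7-tetraazaadamantan-1-ium chloride | O=Cc1cc(C(=O)C[N+]23CN4CN(CN(C4)C2)C3)c[nH]1.[Cl-]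
F4 | step 3 | 2-(5-formyl-1H-pyrrol-3-yl)-2-oxoethan-1-aminium chloride | O=Cc1cc(C(=O)C[NH3+])c[nH]1.[Cl-]
F5 | step 8 | methyl (Z)-2-bromo-3-{4-[2-(5-bromo-1-tosyl-1H-pyrrol-2-yl)-1,3-oxazol-5-yl]-1-tosyl-1H-pyrrol-2-yl}prop-2-enoate | COC(=O)/C(Br)=C/c1cc(-c2cnc(-c3ccc(Br)n3S(=O)(=O)c3ccc(C)cc3)o2)cn1S(=O)(=O)c1ccc(C)cc1
F6 | step 8 | methyl 3-{4-[2-(5-bromo-1-tosyl-1H-pyrrol-2-yl)-1,3-oxazol-5-yl]-1-tosyl-1H-pyrrol-2-yl}prop-2-ynoate | COC(=O)C#Cc1cc(-c2cnc(-c3ccc(Br)n3S(=O)(=O)c3ccc(C)cc3)o2)cn1S(=O)(=O)c1ccc(C)cc1
F7 | step 8 | methyl (E)-3-{4-[2-(5-bromo-1-tosyl-1H-pyrrol-2-yl)-1,3-oxazol-5-yl]-1-tosyl-1H-pyrrol-2-yl}-2-(tributylstannyl)prop-2-enoate | COC(=O)/C(=C\c1cc(-c2cnc(-c3ccc(Br)n3S(=O)(=O)c3ccc(C)cc3)o2)cn1S(=O)(=O)c1ccc(C)cc1)[Sn](CCCC)(CCCC)CCCC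
F8 | step 10 | (E)-2-bromo-3-{4-[2-(5-bromo-1-tosyl-1H-pyrrol-2-yl)-1,3-oxazol-5-yl]-1-tosyl-1H-pyrrol-2-yl}-N-methoxy-N-methylprop-2-enamide | CON(C)C(=O)/C(Br)=C\c1cc(-c2cnc(-c3ccc(Br)n3S(=O)(=O)c3ccc(C)cc3)o2)cn1S(=O)(=O)c1ccc(C)cc1
F9 | step 10 | (E)-3-bromo-4-{4-[2-(5-bromo-1-tosyl-1H-pyrrol-2-yl)-1,3-oxazol-5-yl]-1-tosyl-1H-pyrrol-2-yl}but-3-en-2-one | CC(=O)/C(Br)=C\c1cc(-c2cnc(-c3ccc(Br)n3S(=O)(=O)c3ccc(C)cc3)o2)cn1S(=O)(=O)c1ccc(C)cc1
F10 | step 10 | (E)-5-bromo-6-{4-[2-(5-bromo-1-tosyl-1H-pyrrol-2-yl)-1,3-oxazol-5-yl]-1-tosyl-1H-pyrrol-2-yl}-1,1,1-trifluorohex-5-ene-2,4-dione | O=C(CC(=O)/C(Br)=C\c1cc(-c2cnc(-c3ccc(Br)n3S(=O)(=O)c3ccc(C)cc3)o2)cn1S(=O)(=O)c1ccc(C)cc1)C(F)(F)F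
A1 | alternative 1 | 6-bromo-4-methoxy-3-[2-(1H-pyrrol-2-yl)-1,3-oxazol-5-yl]-1-tosyl-1H-indole | COc1cc(Br)cc2n(S(=O)(=O)c3ccc(C)cc3)cc(-c3cnc(-c4ccc[nH]4)o3)c12
A2 | alternative 1 | 4-[5-(6-bromo-4-methoxy-1-tosyl-1H-indol-3-yl)-1,3-oxazol-2-yl]-4-oxobutanal | COc1cc(Br)cc2n(S(=O)(=O)c3ccc(C)cc3)cc(-c3cnc(C(=O)CCC=O)o3)c12
A3 | alternative 2 | 6-bromo-3-[2-(5-bromo-1-tosyl-1H-pyrrol-2-yl)-1,3-oxazol-5-yl]-4-methoxy-1H-indole | COc1cc(Br)cc2[nH]cc(-c3cnc(-c4ccc(Br)n4S(=O)(=O)c4ccc(C)cc4)o3)c12
A4 | alternative 2 | 5-[1-(4-bromo-2-methoxy-6-nitrophenyl)ethenyl]-2-(5-bromo-1-tosyl-1H-pyrrol-2-yl)-1,3-oxazole | COc1cc(Br)cc([N+](=O)[O-])c1C(=C)c1cnc(-c2ccc(Br)n2S(=O)(=O)c2ccc(C)cc2)o1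
A5 | alternative 3 | 6-bromo-3-[2-(5-bromo-1-tosyl-1H-pyrrol-2-yl)-1,3-oxazol-5-yl]-4-methoxy-1-tosyl-1H-indole (identical with 22) | COc1cc(Br)cc2n(S(=O)(=O)c3ccc(C)cc3)cc(-c3cnc(-c4ccc(Br)n4S(=O)(=O)c4ccc(C)cc4)o3)c12
A6 | alternative 3 | 5-bromo-3-methoxy-2-(trimethylsilyl)phenyl trifluoromethanesulfonate | COc1cc(Br)cc(OS(=O)(=O)C(F)(F)F)c1[Si](C)(C)C
A7 | alternative 3 | N-{2-[2-(5-bromo-1-tosyl-1H-pyrrol-2-yl)-1,3-oxazol-5-yl]-2-oxoethyl}-4-methylbenzenesulfonamide | Cc1ccc(cc1)S(=O)(=O)NCC(=O)c1cnc(-c2ccc(Br)n2S(=O)(=O)c2ccc(C)cc2)o1
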